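**Retrosynthetic overview**
- Target 12 comes from its 5-O-methyl ether 11 by chelation-controlled cleavage of the methoxy group peri to the C4 carbonyl.
- Key disconnection, C2–C1′: 11 comes from C2-metalated 3,5,7,8-tetramethoxychromone (a masked acyl anion / β-acylvinyl anion at a normally electrophilic carbon) and 1-bromo-2,4-dimethoxybenzene 9.
- Chromone 8 comes from ω-methoxy ketone 5 and a one-carbon unit (DMF-DMA), closing through the only free phenol.
- Ketone 5 comes from 1,2,3,5-tetramethoxybenzene 2 (from cheap 3,4,5-trimethoxyphenol 1) by C-acylation with methoxyacetic acid and cleavage of the crowded ortho-methoxy group.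
- Ring order: ring A is bought, ring C is closed in step 3, ring B is attached last in step 4.

Assumption: the target has no stereocentre and no stereogenic double bond, so the "single enantiomer" is the achiral compound itself and no stereocontrol is needed.

**Route**

Step 1
Reactants: 1 3,4,5-trimethoxyphenol
Product: 2 1,2,3,5-tetramethoxybenzene
Conditions: MeI (1.5 equiv), K2CO3 (2 equiv), acetone, reflux
Reagents that add atoms: iodomethane, CI
Why: Williamson O-methylation of the phenoxide (SN2 on MeI) gives the C2-symmetric arene whose two free positions are equivalent; no stereocentre is formed.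

Step 2
Reactants: 2 1,2,3,5-tetramethoxybenzene; 3 methoxyacetic acid
Product: 5 1-(2-hydroxy-3,4,6-trimethoxyphenyl)-2-methoxyethan-1-one, via tetramethoxyphenyl ketone 4 (not isolated)
Conditions: (CF3CO)2O (2.5 equiv), CH2Cl2, 0 °C → rt; volatiles removed in vacuo; then BCl3 (2 equiv), CH2Cl2, −78 → 0 °C; aqueous work-up
Reagents that add atoms: none
Why: Mixed-anhydride (TFAA) Friedel–Crafts acylation of the strongly activated arene avoids the decarbonylation that methoxyacetyl chloride/AlCl3 suffers, and BCl3 then cleaves one carbonyl-flanking methoxy group through a six-membered boron chelate, preferentially the more congested one buttressed by the neighbouring OMe, after which the O–B chelate blocks a second cleavage.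

Step 3
Reactants: 5 1-(2-hydroxy-3,4,6-trimethoxyphenyl)-2-methoxyethan-1-one; 6 N,N-dimethylformamide dimethyl acetal
Product: 8 3,5,7,8-tetramethoxy-4H-chromen-4-one, via enaminone 7 (not isolated)
Conditions: DMF-DMA (2.5 equiv), toluene, 100 °C; then AcOH, 80 °C
Reagents that add atoms: none
Why: Aminomethylenation of the only enolisable CH2 gives a vinylogous amide, and acid-promoted intramolecular oxa-Michael addition of the single free phenol with loss of dimethylamine closes the pyranone (enaminone chromone synthesis), which fixes the 5,7,8-oxygenation pattern.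

Step 4
Reactants: 8 3,5,7,8-tetramethoxy-4H-chromen-4-one; 9 1-bromo-2,4-dimethoxybenzene
Product: 11 2-(2,4-dimethoxyphenyl)-3,5,7,8-tetramethoxy-4H-chromen-4-one, via chromon-2-ylzinc chloride 10 (not isolated)
Conditions: TMPZnCl·LiCl (1.3 equiv), THF, 25 °C; then 9 (1.2 equiv), Pd(OAc)2 (3 mol %), SPhos (6 mol %), THF, 60 °C
Reagents that add atoms: TMPZnCl·LiCl, CC1(C)CCCC(C)(C)N1[Zn]Cl.[Li+].[Cl-] (its ZnCl appears only in intermediate 10)
Why: Deprotonative zincation removes the only vinylic proton (C2–H, acidified by O1, the 3-OMe and the vinylogous carbonyl) to give a C2 carbanion, i.e. an α-alkoxyvinyl (masked acyl) and β-acylvinyl (homoenolate-type) nucleophile at an innately electrophilic carbon, which Negishi cross-coupling joins to the electrophilic C–Br carbon of 9; no stereocentre is formed.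

Step 5
Reactants: 11 2-(2,4-dimethoxyphenyl)-3,5,7,8-tetramethoxy-4H-chromen-4-one
Product: 12 2-(2,4-dimethoxyphenyl)-5-hydroxy-3,7,8-trimethoxy-4H-chromen-4-one
Conditions: AlCl3 (4 equiv), MeCN, 25 → 50 °C; then dilute aqueous acid, brief warming
Reagents that add atoms: none
Why: Chelation-controlled Lewis-acid demethylation, in which aluminium bridges C4=O and the peri 5-OMe in a six-membered chelate and chloride removes that methyl, while the 3-OMe (poorer five-membered chelate) and the unchelated 7-, 8-, 2′- and 4′-OMe groups remain.

**Compound list**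

1 | 3,4,5-trimethoxyphenol | COc1cc(O)cc(OC)c1OC | starting material
2 | 1,2,3,5-tetramethoxybenzene | COc1cc(OC)c(OC)c(OC)c1 | intermediate
3 | methoxyacetic acid | COCC(=O)O | starting material
4 | 2-methoxy-1-(2,3,4,6-tetramethoxyphenyl)ethan-1-one | COCC(=O)c1c(OC)c(OC)c(OC)cc1OC | intermediate (not isolated)
5 | 1-(2-hydroxy-3,4,6-trimethoxyphenyl)-2-methoxyethan-1-one | COCC(=O)c1c(O)c(OC)c(OC)cc1OC | intermediate
6 | N,N-dimethylformamide dimethyl acetal | COC(OC)N(C)C | starting material
7 | (Z)-3-(dimethylamino)-1-(2-hydroxy-3,4,6-trimethoxyphenyl)-2-methoxyprop-2-en-1-one (NMe2 trans to the carbonyl) | CO/C(=C\N(C)C)C(=O)c1c(O)c(OC)c(OC)cc1OC | intermediate (not isolated)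
8 | 3,5,7,8-tetramethoxy-4H-chromen-4-one | COc1coc2c(OC)c(OC)cc(OC)c2c1=O | intermediate
9 | 1-bromo-2,4-dimethoxybenzene | COc1ccc(Br)c(OC)c1 | starting material
10 | (3,5,7,8-tetramethoxy-4-oxo-4H-chromen-2-yl)zinc chloride (LiCl complex) | COc1c([Zn]Cl)oc2c(OC)c(OC)cc(OC)c2c1=O | intermediate (not isolated)
11 | 2-(2,4-dimethoxyphenyl)-3,5,7,8-tetramethoxy-4H-chromen-4-one | COc1ccc(-c2oc3c(OC)c(OC)cc(OC)c3c(=O)c2OC)c(OC)c1 | intermediate
12 | 2-(2,4-dimethoxyphenyl)-5-hydroxy-3,7,8-trimethoxy-4H-chromen-4-one (5-hydroxy-3,7,8,2′,4′-pentamethoxyflavone) | COc1ccc(-c2oc3c(OC)c(OC)cc(O)c3c(=O)c2OC)c(OC)c1 | target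

**Totals**

Total step count: 5. Longest linear sequence: 5 (1 → 2 → 5 → 8 → 11 → 12); compounds 3, 6 and 9 are bought.

**Steps most likely to fail, with fallbacks**

Step 4 is the riskiest. The zincation is expected at C2 by analogy with simpler chromones, but the coupling joins two congested, electron-rich partners (3-OMe beside the C–Zn bond, 2-OMe beside the C–Br bond). If the coupling stalls, the roles of the partners are exchanged. The fallback sets out from zinc reagent 10, which is quenched with I2 (THF, 0 °C) to give 2-iodo-3,5,7,8-tetramethoxy-4H-chromen-4-one F2, a vinylogous acyl iodide that is isolated. F2 is then coupled with commercial 2,4-dimethoxyphenylboronic acid under Suzuki–Miyaura conditions (Pd(dppf)Cl2, K3PO4, dioxane/H2O, 80 °C), and the route is rejoined at 11.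

Step 2 is next. The mixed anhydride may trifluoroacetylate the arene, and BCl3 on crude material may cleave the wrong ortho-methoxy group or the side-chain OMe. Cleavage of the other ortho-methoxy group would lead to the 5,6,7-pattern, so the structure of 5 must be confirmed. The fallback sets out from 2 and makes the C–C bond by directed ortho-lithiation instead of electrophilic substitution. n-BuLi/TMEDA (THF, 0 °C) gives (2,3,4,6-tetramethoxyphenyl)lithium F1 at the position between two methoxy groups. F1 is acylated with N-methoxy-N-methyl-2-methoxyacetamide (−78 °C → rt) to give ketone 4, which is now isolated and purified. Pure 4 is treated with BCl3 (1.05 equiv, CH2Cl2, −78 °C), and the route is rejoined at 5.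

Step 5 is third. Both the 5-OMe and the 3-OMe flank the carbonyl, and AlCl3 may not discriminate them cleanly among six methoxy groups. The fallback moves the selectivity from the cleavage to the alkylation. It sets out from 11, which is pushed with excess AlBr3 (MeCN, 50–60 °C) to 2-(2,4-dimethoxyphenyl)-3,5-dihydroxy-7,8-dimethoxy-4H-chromen-4-one F3. Only the 3-OH of F3 is then methylated (Me2SO4 1.05 equiv, K2CO3, acetone, rt), because the strongly chelated 5-OH is inert under these conditions, and the route is rejoined at 12.

**Further compounds**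

F1 | step 2 | (2,3,4,6-tetramethoxyphenyl)lithium | [Li]c1c(OC)cc(OC)c(OC)c1OC
F2 | step 4 | 2-iodo-3,5,7,8-tetramethoxy-4H-chromen-4-one | COc1c(I)oc2c(OC)c(OC)cc(OC)c2c1=O
F3 | step 5 | 2-(2,4-dimethoxyphenyl)-3,5-dihydroxy-7,8-dimethoxy-4H-chromen-4-one | COc1ccc(-c2oc3c(OC)c(OC)cc(O)c3c(=O)c2O)c(OC)c1
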